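The numbers are those of an exercise; the flask was simulated.

Count first what cannot change: each nucleophile spent takes with it either one electrophile, as product, or one protic impurity, as quenched reagent.

    nucleophile + acid set free ⇌ protonated nucleophile, settled at all times (K1 = 41 /M)
    acid set free + free base ⇌ salt of the base (K2 = 2.2 × 10⁵ /M, k2 = 8.6 /M/s)
    electrophile ⇌ dormant form (K3 = 0.35, k3 = 0.057 /s)
    electrophile + nucleophile ⇌ acid set free + product (K4 = 31, k4 = 0.52 /M/s)
    nucleophile + protic impurity → quenched reagent (k5 = 0.15 /M/s)

electrophile 0.45 M; nucleophile 0.450 M; free base 0.360 M; protic impurity 0.450 M; time 3.0 min

- part of the electrophile that has reacted at 3.0 min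
- share of the unused nucleophile that is free and not bound as protonated nucleophile, at 3.0 min

The step from acid to salt of the base need not stand at balance while acid is being made, so use its constant for the end of the run. With the charged amounts, K2[free base] is 79000 and K1[nucleophile] is 18, so once that balance stands with free base remaining, take the acid as held by the base. Electrophile and dormant form relax with a half-life of 0.0525 min, short against 3.0 min, so at the end take 74.1% of their sum as electrophile. During the race for nucleophile that share is a working figure: the half-life of electrophile by its reaction with nucleophile, 3.0 s, is of like size, and dormant form starts from zero, so the pair lags behind its balance.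

Now divide the two rates of the nucleophile. Let x be the fraction of electrophile plus dormant form remaining, y the fraction of protic impurity remaining. Holding the working share through the race, x = y^S, with the selectivity factor S = k4/(k5(1+K3)) = 2.57.

Solve two extremes in the head. With a silent impurity, free base as charged, 0.360 M, takes the acid of as much product; past that, count each further product as costing a second nucleophile, bound as protonated nucleophile, so x is about 0.100 and c about 92.6%. With S at 1, equal charges split evenly, x is half, and c is 63.0%. This flask lies between.

Impurity alone would halve the nucleophile in 10.3 s, short against the run, so take it as spent. Its charge equals both others, so x + y = 1. Try y = 0.667: the power gives 0.353, the balance 0.333. Split the difference, x = 0.343, and my c is 74.6%. Product is then 0.296 M, below the base charged, leaving 0.0644 M free base, so my fr is 99.9%.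

The forecast gives 75% (70% to 81%) and 99.9% (98% to 100%), holding that “the excess base mops up the acid almost completely”.

The flask gives 75.6% and 99.9%. It keeps 67% of its protic impurity at 3.00 min; raised to S, that is 35.7%, while electrophile and dormant form together stand at 32.9%. Take the neighbour flask with 0.77 M of electrophile, other charges unchanged. Its balance reads x = 1 − y[protic impurity]/[electrophile], both as charged. At y = 0.800, power and balance give 0.564 and 0.532, their midpoint 0.548, so c is 59.4%. That neighbour flask gives 60.7%.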